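## Retrosynthetic overview

1. The sulfate ester is removed last, which leaves the free phenol bromoiesol B. Its OH comes from a formyl group by Baeyer–Villiger oxidation, so ring A travels as a benzaldehyde.
2. The key disconnection is the ring B–O–ring C ether. This carbon–oxygen bond is made by an iodine-to-oxygen aryl shift inside a diaryliodonium phenolate. The iodine starts on ring B and ends as the ring C iodide. The precursors are the ring A–O–ring B aryl iodide and (5-bromo-2-hydroxyphenyl)boronic acid.
3. The ring A–O–ring B ether comes from SNAr of 3,4,5-tribromo-2-iodophenoxide on 3,5-dibromo-2-fluorobenzaldehyde.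
4. The iodophenol comes from ortho-iodination of 3,4,5-tribromophenol.
5. No ring is built. The three benzene rings are bought and joined in the order B + A, then C.

Assumption: the target has no stereocentre and no configurationally stable axis, so it is achiral and there is no enantiomer to select; the sulfate is delivered in the protonated form drawn.

## Route

**Step 1**
Reactants: 1 3,4,5-tribromophenol
Product: 2 3,4,5-tribromo-2-iodophenol
Conditions: NIS (1.0 equiv), TsOH·H2O (10 mol%), MeCN, 0 °C to rt
Reagents that add atoms: N-iodosuccinimide, O=C1CCC(=O)N1I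
Why: Hydroxyl-directed electrophilic aromatic iodination; the para position is blocked by Br and the two ortho positions are equivalent, so one equivalent of NIS gives a single mono-iodide.

**Step 2**
Reactants: 2 3,4,5-tribromo-2-iodophenol; 3 3,5-dibromo-2-fluorobenzaldehyde
Product: 4 3,5-dibromo-2-(3,4,5-tribromo-2-iodophenoxy)benzaldehyde
Conditions: K2CO3 (1.5 equiv), DMAc, 100 °C
Reagents that add atoms: none
Why: SNAr (addition–elimination through a Meisenheimer complex) at the C–F carbon, which is activated by the ortho formyl group and the flanking Br, while the bromides and the iodide of both partners are unactivated and stay.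

**Step 3**
Reactants: 4 3,5-dibromo-2-(3,4,5-tribromo-2-iodophenoxy)benzaldehyde; 5 (5-bromo-2-hydroxyphenyl)boronic acid
Product: 9 3,5-dibromo-2-[3,4,5-tribromo-2-(4-bromo-2-iodophenoxy)phenoxy]benzaldehyde, via diacetoxyiodane 6 (not isolated), via hydroxyaryl iodonium triflate 7 (not isolated), via iodonium phenolate 8 (not isolated)
Conditions: a) Selectfluor (1.2 equiv), MeCN/AcOH 4:1, 40 °C, dark; evaporate, take up in CH2Cl2, filter off salts; b) 5 (1.05 equiv), TfOH (1.0 equiv), CH2Cl2/MeCN, −40 to 0 °C; c) K2CO3 (4 equiv), MeCN, 0 to 50 °C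
Reagents that add atoms: none
Why: Proposed new method: an iodine-conserving, transposing etherification in which Selectfluor/AcOH raises the aryl iodide of 4 to the diacetoxy-λ3-iodane 6 without touching the aldehyde, TfOH-activated 6 undergoes ipso boron-to-iodine exchange at the C–B carbon of 5 (the most nucleophilic site, ortho to OH; the acid keeps the phenol off iodine, no external nucleophile is present and the 4-bromophenol is only weakly electron-rich, so dearomatising oxidation should lose) to give 7, and K2CO3 unmasks phenolate 8, whose oxygen attacks the ipso carbon of the electron-poor, doubly ortho-substituted ring B through a five-membered transition state (intramolecular ligand coupling, a Smiles-like 1,4-aryl shift from iodine to oxygen), forming the ring B–O bond and leaving the iodine as the ortho iodide of ring C; the closest known reaction types are the regiospecific synthesis of diaryliodonium salts from arylboronic acids and the 1,4-aryl migration of nitro-stabilised 2-(aryliodonio)phenolates and of ortho-sulfonyloxy diaryliodonium salts to 2-iodo diaryl ethers, none of which has been shown with an unprotected hydroxyarylboronic acid, a non-activated halophenolate or a polyhalogenated 2,6-disubstituted migrating aryl.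

**Step 4**
Reactants: 9 3,5-dibromo-2-[3,4,5-tribromo-2-(4-bromo-2-iodophenoxy)phenoxy]benzaldehyde
Product: 11 3,5-dibromo-2-[3,4,5-tribromo-2-(4-bromo-2-iodophenoxy)phenoxy]phenol (bromoiesol B), via aryl formate 10 (not isolated)
Conditions: mCPBA (2 equiv), KH2PO4, CH2Cl2, reflux; aq NaHSO3 wash; then MeOH, cat. HCl, rt
Reagents that add atoms: 3-chloroperoxybenzoic acid, OOC(=O)c1cccc(Cl)c1
Why: Baeyer–Villiger (Dakin-type) oxidation in which the ortho aryloxy lone pair favours migration of ring A over hydride in the Criegee adduct, the phosphate buffer and the bisulfite wash keep or return the ring C iodine in the monovalent state, and acid-catalysed methanolysis removes the formyl group.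

**Step 5**
Reactants: 11 3,5-dibromo-2-[3,4,5-tribromo-2-(4-bromo-2-iodophenoxy)phenoxy]phenol
Product: 13 3,5-dibromo-2-[3,4,5-tribromo-2-(4-bromo-2-iodophenoxy)phenoxy]phenyl hydrogen sulfate (bromoiesol B sulfate), via pyridinium sulfate 12 (not isolated)
Conditions: SO3·pyridine (4 equiv), pyridine, 40 °C; then strong-acid cation-exchange resin (H+ form), MeOH/H2O, 0 °C, freeze-dry
Reagents that add atoms: sulfur trioxide–pyridine complex, [O-]S(=O)(=O)[n+]1ccccc1
Why: O-sulfation of a phenol with an SO3–amine complex; the halogenated rings are too deactivated for C-sulfonation, and cold proton exchange gives the hydrogen sulfate as drawn.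

## Compound list

1 | 3,4,5-tribromophenol | Oc1cc(Br)c(Br)c(Br)c1 | starting material
2 | 3,4,5-tribromo-2-iodophenol | Oc1cc(Br)c(Br)c(Br)c1I | intermediate
3 | 3,5-dibromo-2-fluorobenzaldehyde | O=Cc1cc(Br)cc(Br)c1F | starting material
4 | 3,5-dibromo-2-(3,4,5-tribromo-2-iodophenoxy)benzaldehyde | O=Cc1cc(Br)cc(Br)c1Oc1cc(Br)c(Br)c(Br)c1I | intermediate
5 | (5-bromo-2-hydroxyphenyl)boronic acid | OB(O)c1cc(Br)ccc1O | starting material
6 | [2,3,4-tribromo-6-(2,4-dibromo-6-formylphenoxy)phenyl]-λ3-iodanediyl diacetate | O=Cc1cc(Br)cc(Br)c1Oc1cc(Br)c(Br)c(Br)c1I(OC(C)=O)OC(C)=O | intermediate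
7 | (5-bromo-2-hydroxyphenyl)[2,3,4-tribromo-6-(2,4-dibromo-6-formylphenoxy)phenyl]iodonium trifluoromethanesulfonate | O=Cc1cc(Br)cc(Br)c1Oc1cc(Br)c(Br)c(Br)c1[I+]c1cc(Br)ccc1O.[O-]S(=O)(=O)C(F)(F)F | intermediate
8 | 4-bromo-2-{[2,3,4-tribromo-6-(2,4-dibromo-6-formylphenoxy)phenyl]iodonio}phenolate | O=Cc1cc(Br)cc(Br)c1Oc1cc(Br)c(Br)c(Br)c1[I+]c1cc(Br)ccc1[O-] | intermediate
9 | 3,5-dibromo-2-[3,4,5-tribromo-2-(4-bromo-2-iodophenoxy)phenoxy]benzaldehyde | O=Cc1cc(Br)cc(Br)c1Oc1cc(Br)c(Br)c(Br)c1Oc1ccc(Br)cc1I | intermediate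
10 | 3,5-dibromo-2-[3,4,5-tribromo-2-(4-bromo-2-iodophenoxy)phenoxy]phenyl formate | O=COc1cc(Br)cc(Br)c1Oc1cc(Br)c(Br)c(Br)c1Oc1ccc(Br)cc1I | intermediate
11 | 3,5-dibromo-2-[3,4,5-tribromo-2-(4-bromo-2-iodophenoxy)phenoxy]phenol (bromoiesol B) | Oc1cc(Br)cc(Br)c1Oc1cc(Br)c(Br)c(Br)c1Oc1ccc(Br)cc1I | intermediate
12 | pyridinium 3,5-dibromo-2-[3,4,5-tribromo-2-(4-bromo-2-iodophenoxy)phenoxy]phenyl sulfate | [O-]S(=O)(=O)Oc1cc(Br)cc(Br)c1Oc1cc(Br)c(Br)c(Br)c1Oc1ccc(Br)cc1I.c1cc[nH+]cc1 | intermediate
13 | 3,5-dibromo-2-[3,4,5-tribromo-2-(4-bromo-2-iodophenoxy)phenoxy]phenyl hydrogen sulfate (bromoiesol B sulfate) | O=S(=O)(O)Oc1cc(Br)cc(Br)c1Oc1cc(Br)c(Br)c(Br)c1Oc1ccc(Br)cc1I | target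

## Step count and risks

Total steps: 5. Longest linear sequence: 5 (1 → 2 → 4 → 9 → 11 → 13).

**Step 3, the new step, carries the highest risk.** Iodane 6 may oxidise the free phenol of 5, or 5 may protodeboronate before the boron-to-iodine exchange. The fallback sets out from 4 and comes back at 9, and it uses only known chemistry:
- 4 is oxidised as before to 6.
- 6 is condensed with 1,3,5-trimethoxybenzene and TsOH·H2O in MeCN to give the isolable [2,3,4-tribromo-6-(2,4-dibromo-6-formylphenoxy)phenyl](2,4,6-trimethoxyphenyl)iodonium 4-methylbenzenesulfonate F1.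
- This salt O-arylates commercial 4-bromo-2-iodophenol (K2CO3, toluene/MeCN, 60 °C) in a metal-free phenol arylation. The electron-rich trimethoxyphenyl group stays on iodine as the dummy ligand. The electron-poor, doubly ortho-substituted ring B is transferred, which gives 9.

**Step 2 may stall.** The phenoxide of 2 is weakly nucleophilic and flanked by iodine, and it attacks a C–F carbon that is hindered on both sides. The fallback sets out from 1 and comes back at 4 by reversing the order of bond formation:
- The unhindered phenoxide of 1 is joined to 3 (K2CO3, DMAc, 80 °C) to give 3,5-dibromo-2-(3,4,5-tribromophenoxy)benzaldehyde F2.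
- The iodine is then introduced by superelectrophilic iodination (NIS, TfOH, CH2Cl2, 0 °C to rt).
- Iodination occurs at one of the two equivalent ring B positions ortho to the ether oxygen. The free positions of ring A are both meta to that oxygen and deactivated by the protonated aldehyde, so the product is 4.

**Step 4 may suffer from a competing hydride shift.** On the electron-poor ring A, hydride shift in the Criegee adduct can give the carboxylic acid instead of the formate. The fallback sets out from 9 and comes back at 11. It replaces the formyl group with an acetyl group, which has no migrating hydride: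
- AlMe3 (toluene/CH2Cl2, −20 °C) adds to the aldehyde without halogen–metal exchange. The product is racemic 1-{3,5-dibromo-2-[3,4,5-tribromo-2-(4-bromo-2-iodophenoxy)phenoxy]phenyl}ethanol F3.
- Dess–Martin periodinane erases the transient stereocentre and gives 1-{3,5-dibromo-2-[3,4,5-tribromo-2-(4-bromo-2-iodophenoxy)phenoxy]phenyl}ethanone F4.
- Baeyer–Villiger oxidation (mCPBA, TFA, CH2Cl2, with a NaHSO3 work-up that returns any oxidised iodine to the iodide) gives 3,5-dibromo-2-[3,4,5-tribromo-2-(4-bromo-2-iodophenoxy)phenoxy]phenyl acetate F5.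
- Methanolysis (K2CO3, MeOH) then gives 11.

## Further compounds

F1 | step 3 | [2,3,4-tribromo-6-(2,4-dibromo-6-formylphenoxy)phenyl](2,4,6-trimethoxyphenyl)iodonium 4-methylbenzenesulfonate | O=Cc1cc(Br)cc(Br)c1Oc1cc(Br)c(Br)c(Br)c1[I+]c1c(OC)cc(OC)cc1OC.Cc1ccc(cc1)S(=O)(=O)[O-]
F2 | step 2 | 3,5-dibromo-2-(3,4,5-tribromophenoxy)benzaldehyde | O=Cc1cc(Br)cc(Br)c1Oc1cc(Br)c(Br)c(Br)c1
F3 | step 4 | 1-{3,5-dibromo-2-[3,4,5-tribromo-2-(4-bromo-2-iodophenoxy)phenoxy]phenyl}ethanol (racemic) | CC(O)c1cc(Br)cc(Br)c1Oc1cc(Br)c(Br)c(Br)c1Oc1ccc(Br)cc1I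
F4 | step 4 | 1-{3,5-dibromo-2-[3,4,5-tribromo-2-(4-bromo-2-iodophenoxy)phenoxy]phenyl}ethanone | CC(=O)c1cc(Br)cc(Br)c1Oc1cc(Br)c(Br)c(Br)c1Oc1ccc(Br)cc1I
F5 | step 4 | 3,5-dibromo-2-[3,4,5-tribromo-2-(4-bromo-2-iodophenoxy)phenoxy]phenyl acetate | CC(=O)Oc1cc(Br)cc(Br)c1Oc1cc(Br)c(Br)c(Br)c1Oc1ccc(Br)cc1I
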